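The leak of adduct to decomposed reagent, 0.091 h⁻¹, over its return to substrate and partner, 2.72 h⁻¹, is a ratio of 0.0335, far below one, so adduct stays close to equilibrium with free substrate and partner while it leaks.

    adduct ⇌ product (K1 = 1.4, k1 = 0.16 h⁻¹)
    substrate + partner ⇌ adduct (K2 = 0.081 L mol⁻¹, k2 = 0.22 L mol⁻¹ h⁻¹)
    adduct → decomposed reagent (k3 = 0.091 h⁻¹)

| flask | substrate | partner | time |
|---|---|---|---|
| winter | 0.80 M | 0.595 M | 8.0 d |
| midnight | 1.2 M | 0.595 M | 8.0 d |
| spring | 2.0 M | 0.595 M | 8.0 d |
| dawn | 3.0 M | 0.595 M | 8.0 d |

- "hardly changes" means that all values lie within two and a half points (for a concentration: within two and a half percent of the largest)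
- run time (winter): 8.0 d

1. [product] at the end for winter, midnight, spring, dawn, in this order
2. how that number moves from the first to the last of them (rises, then falls / falls all the way / hardly changes / falls, then rises / rises all the way)

Two chemists dispute the row. The first holds to equilibrium: [product] = K1·K2·[substrate]·[partner], with a share of the partner bound. That gives 0.0467 M for winter and 0.128 M for dawn, rising with the charge.

The second counts the leak. Free partner, adduct and product form one pool, which is free partner times 1 + (1 + K1)·K2·[substrate]. The pool loses k3·[adduct], so while [substrate] holds still it decays first-order in the pool (pseudo-first-order), and its count of e-folds over the run is n = k3·K2·[substrate]·t / (1 + (1 + K1)·K2·[substrate]). For dawn, taken at its charge, n is 2.68.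

Since [product] goes as [substrate]·exp(−n) / (1 + (1 + K1)·K2·[substrate]), it stops gaining from more substrate where n is one. That gives 0.819 M: the balance concentration, the [substrate] at which the partner pool falls by a factor e over the run.

My own reckoning adds what the leak removes from the substrate, 0.376 M at that point, and puts the turn at a charge of 1.20 M. Winter lies below this, midnight lies on it and spring lies above it. This gives a turn, not a row.

The forecast sides with the second chemist: 0.014 M, 0.016 M, 0.015 M, 0.011 M, shape rises, then falls, since by the end “the greater loss of partner wins out”.

The flask gives 0.0145 M, 0.0162 M, 0.0150 M, 0.0115 M: rises, then falls, with the turn read at 1.3 M. The first chemist keeps the charges below that reading, where winter to midnight does rise.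

In winter, adduct and product relax into each other with a half-life of 0.105 d, much shorter than the 8.0 d run, and at the end they stand at a ratio of 1.46 against K1 of 1.4. Winter ends at 0.472 M [substrate], below the balance concentration of 0.819 M. Spring ends at 1.49 M, above it, with a local order of −0.43. Dawn ends at 2.44 M, further above, with partner at 6.40% of its charge.

The constants are invented; the run is a simulation.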